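At the reading at 4.0 d, what counts is how much substrate partner has turned into target, and the earlier runs show that free substrate is not the whole of what remains.

| flask | substrate | partner | temperature | remark | time |
|---|---|---|---|---|---|
| epsilon | 0.25 M | 0.25 M | −10 °C | run made earlier |  |
| beta | 0.35 M | 0.25 M | 5 °C | run made earlier |  |
| eta | 0.55 M | 0.25 M | −10 °C | run made earlier |  |
| red | 0.25 M | 0.250 M |  | everything together at the start at −15 °C, warmed to 5 °C at 3.0 d | 4.0 d |
| grey | 0.25 M | 0.250 M (fed, over 3.0 d) | 5 °C | all else is in the flask from the start; the feed brings no volume worth counting | 4.0 d |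
| blue | 0.25 M | 0.250 M (in portions, 4, over 3.0 d) | 5 °C | first portion at the start, last at 3.0 d | 4.0 d |
| green | 0.25 M | 0.250 M | 5 °C | everything together at the start | 4.0 d |
| teal | 0.25 M (fed, over 3.0 d) | 0.250 M |  | the addition at −15 °C, then warmed to 5 °C; the feed brings no volume worth counting | 4.0 d |

- epsilon (time / d: target / %, substrate / %): 0.625: 40.3, 24.8; 1.67: 65.3, 14.4; 4.00: 83.1, 7.5; 8.00: 92.5, 4.4
- beta (time / d: target / %, substrate / %): 0.417: 50.9, 23.5; 1.04: 64.4, 18.1; 2.08: 70.8, 17.0; 3.00: 70.6, 15.3
- eta (time / d: target / %, substrate / %): 0.833: 31.4, 31.0; 2.00: 41.1, 29.9; 4.00: 45.0, 27.7; 6.00: 44.4, 29.5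

(readings scatter by 0.5 percentage points)

1. the best flask by amount of target, in percent of the substrate charged; "all alike" if 1.5 percentage points covers them all (red / grey / blue / green / teal / all alike)
2. amount of target at the end, in percent of the substrate charged, red
3. amount of target at the end, in percent of the substrate charged, grey
4. amount of target at the end, in percent of the substrate charged, blue
5. amount of target at the end, in percent of the substrate charged, green
6. amount of target at the end, in percent of the substrate charged, teal

- a reading of substrate is of its free form alone

The balance of partner, the limiting reagent of the beta run, starts the reckoning: by 2.08 d target reads 0.248 M against a charge of 0.25 M, a gap of about 0.00220 M between the two. What then stands beside target is free substrate and a part that no reading shows. The unseen substrate per free substrate, called here the hidden ratio, is read over the last two beta readings as 0.814 at 5 °C. In a flask with equal charges, each partner spent takes one substrate, so c(partner) equals c(substrate) times 1.81.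

The ladder at 5 °C has three rungs. The fastest is the passage of free substrate into whatever no reading shows, and by the first beta reading at 0.417 d that unseen part already stands at 25.6%. Next comes the meeting with partner: taken as second order, that reading gives 0.311 d for equal charges of 0.250 M to fall to half. Slowest is the tail, since 4.0 d is far longer than that time and yet the rate falls with the square of c(partner). My own reckoning for green therefore leaves 7.22% unreacted, which means 92.8% target and 3.98% free substrate. The other flasks each spend 3.0 d of the 4.0 d cold or with a charge still going in, so green is my pick.

The forecast names green, with 86% for red, 87% for grey, 87% for blue, 92% for green and 82% for teal, holding that “free substrate sits in a reversible reservoir”.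

The flasks give 87.7% for red, 90.0% for grey, 88.3% for blue, 95.5% for green and 84.0% for teal, so the best is green.

    partner + tautomer → target (k = 2.70 M⁻¹ h⁻¹, Ea = 58.0 kJ mol⁻¹)
    substrate + partner ⇌ isomer of the product (K = 6.30 M⁻¹, k = 1.40 M⁻¹ h⁻¹, Ea = 50.0 kJ mol⁻¹, ΔH = 20.0 kJ mol⁻¹)
    substrate ⇌ tautomer (K = 0.750, k = 2.80 h⁻¹, Ea = 73.0 kJ mol⁻¹, ΔH = −10.0 kJ mol⁻¹)
    (constants at 5 °C)

The unseen forms are the tautomer and the isomer of the product: green at 4.00 d holds 1.85% of tautomer and 0.190% of the isomer beside 2.48% of substrate, a ratio of 0.823 against the hidden ratio of 0.814. A neighbour of green charged with 0.062 M of partner ends with 24.8% target, so the ratio gives 41.5% free substrate, and that flask holds 43.0%. Green has not come to rest: left ten times as long, to 40.0 d, it gains a further 4.1 percentage points and reaches 99.6%, while teal climbs from 84.0% to 99.6%.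

The numbers in the tables were generated by integration with constants of no real substance; the scatter is artificial.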